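**Retrosynthetic overview**
- The target comes from the tris-MOM 3-O-acetate by global MOM removal. The acetate is put on the only free OH right after ring C is made.
- Ring C (the C2–C3 bond and both stereocentres) comes from an enantioselective, acid-catalysed ring contraction of a racemic seven-membered 2-aryl-1,3-benzodioxepin-5-one. In it, C2 shifts from the acetal oxygen to the neighbouring carbon.
- The dioxepinone comes from acetalisation of an ortho-hydroxyaryl hydroxymethyl ketone with 4-(MOM-oxy)benzaldehyde, itself made from MOM-protected 4-bromophenol and DMF.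
- The hydroxyketone comes from ortho-C-acylation of the mirror-symmetric 4-methoxy-3,5-bis(MOM-oxy)phenol with acetoxyacetyl chloride. The free OH para to OMe fixes the 6-methoxy pattern.
- The phenol comes from MOM-protected resorcinol by lithiation/oxidation/methylation at C2 and iridium C–H borylation/oxidation at C5. Ring order: rings A and B are bought, then the seven-membered acetal ring is formed, then ring C.

Assumption: the SMILES is read as the (2R,3R)-trans isomer, the two MOM ethers used as starting materials are bought as such, and the catalyst is taken as the antipode that delivers (2R,3R).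

**Step 1**
Reactants: 1 1,3-bis(methoxymethoxy)benzene
Product: 5 2-methoxy-1,3-bis(methoxymethoxy)benzene, via aryllithium 2 (not isolated), via dimethyl arylboronate 3 (not isolated), via phenol 4 (not isolated)
Conditions: n-BuLi, THF, 0 °C; B(OMe)3, −78 °C to rt; 30% H2O2, aq. NaOH, 0 °C; then Me2SO4, rt
Reagents that add atoms: hydrogen peroxide OO; dimethyl sulfate COS(=O)(=O)OC
Why: Directed ortho-metalation takes the C2–H flanked by two coordinating MOM-oxy groups, and the borate formation, peroxide oxidation of the C–B bond and Williamson-type O-methylation of the phenoxide all run in the same alkaline flask; no stereocentre is formed.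

**Step 2**
Reactants: 5 2-methoxy-1,3-bis(methoxymethoxy)benzene
Product: 7 4-methoxy-3,5-bis(methoxymethoxy)phenol, via aryl pinacolboronate 6 (not isolated)
Conditions: [Ir(OMe)(cod)]2 (1.5 mol%), 4,4'-di-tert-butyl-2,2'-bipyridine (3 mol%), B2pin2 (0.6 equiv), THF, 80 °C; then 30% H2O2, aq. NaOH, 0 °C
Reagents that add atoms: hydrogen peroxide OO
Why: Sterically governed iridium-catalysed aromatic C–H borylation touches only C5–H, the one ring hydrogen without an ortho substituent, and one-pot boronate oxidation gives the phenol while the MOM groups are inert to both stages.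

**Step 3**
Reactants: 7 4-methoxy-3,5-bis(methoxymethoxy)phenol; 8 acetoxyacetyl chloride
Product: 11 2-hydroxy-1-[6-hydroxy-3-methoxy-2,4-bis(methoxymethoxy)phenyl]ethan-1-one, via bromomagnesium phenolate 9 (not isolated), via acetoxy ketone 10 (not isolated)
Conditions: EtMgBr, Et2O/toluene, 0 °C; 8, toluene, 0 °C to rt; then MeOH, K2CO3 (10 mol%), 0 °C, argon
Reagents that add atoms: none
Why: Metal-template ortho-acylation (a Friedel–Crafts type reaction of a magnesium phenolate that needs no strong Lewis acid, so the MOM groups survive) can give only one ketone because para is blocked and the two ortho positions are equivalent, and the activated primary acetate is then removed by mild transesterification.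

**Step 4**
Reactants: 12 1-bromo-4-(methoxymethoxy)benzene
Product: 14 4-(methoxymethoxy)benzaldehyde, via aryllithium 13 (not isolated)
Conditions: n-BuLi, THF, −78 °C; DMF, −78 °C to rt; H2O
Reagents that add atoms: N,N-dimethylformamide CN(C)C=O
Why: Bromine–lithium exchange followed by Bouveault-type formylation with DMF is fast and clean, and the MOM ether tolerates it.

**Step 5**
Reactants: 11 2-hydroxy-1-[6-hydroxy-3-methoxy-2,4-bis(methoxymethoxy)phenyl]ethan-1-one; 14 4-(methoxymethoxy)benzaldehyde
Product: 16 7-methoxy-6,8-bis(methoxymethoxy)-2-[4-(methoxymethoxy)phenyl]-1,3-benzodioxepin-5(4H)-one (racemic at C2), via dimethyl acetal 15 (not isolated)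
Conditions: 14, HC(OMe)3 (1.05 equiv), PPTS (5 mol%), toluene, rt; then 11, 5 Å MS, 60 °C
Reagents that add atoms: none
Why: Acid-catalysed transacetalisation closes the seven-membered 1,3-dioxepine ring from the 1,4-related phenol and primary alcohol, as with ortho-xylylene-type diols; PPTS ionises only the 4-alkoxybenzylidene acetal and is too weak to cleave MOM or enolise the ketone, and the racemic acetal carbon is harmless because it is planarised in the next step.

**Step 6**
Reactants: 16 7-methoxy-6,8-bis(methoxymethoxy)-2-[4-(methoxymethoxy)phenyl]-1,3-benzodioxepin-5(4H)-one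
Product: 18 (2R,3R)-6-methoxy-5,7-bis(methoxymethoxy)-2-[4-(methoxymethoxy)phenyl]-4-oxochroman-3-yl acetate, via 3-hydroxyflavanone 17 (not isolated)
Conditions: 3,3'-bis(2,4,6-triisopropylphenyl)-BINOL N-triflylphosphoramide (5 mol%, antipode chosen for (2R,3R)-17), toluene (0.02 M), 5 Å MS, 40 °C; then pyridine, Ac2O, 0 °C to rt
Reagents that add atoms: acetic anhydride CC(=O)OC(C)=O
Why: Proposed new method: the chiral acid protonates the alkyl acetal oxygen O3 and cleaves C2–O3 to a 4-alkoxybenzyl/aryloxocarbenium ion paired with the chiral anion; the freed hydroxyketone enolises to the hydrogen-bonded Z-enediol, whose O-attack only regenerates 16, whereas attack of its carbon (old C4) on C2 through a chair-like 6-(enolendo)-endo-trig transition state with aryl and oxygen both equatorial is productive, so C2 moves from O3 to the adjacent carbon (a stepwise cationic 1,2 O-to-C shift that contracts the seven-membered ring to ring C) and sets (2R,3R) inside the catalyst pocket; any cis isomer drains to trans by reversible C2–O1 ionisation while C3 stays fixed, and acetylation in the same flask makes the process irreversible; the closest known reaction types are the Petasis–Ferrier rearrangement and its chiral-phosphoric-acid-catalysed aza variant (both 1,3-shifts) and the anionic [1,2]-Wittig rearrangement of acetals.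

**Step 7**
Reactants: 18 (2R,3R)-6-methoxy-5,7-bis(methoxymethoxy)-2-[4-(methoxymethoxy)phenyl]-4-oxochroman-3-yl acetate
Product: 19 6-methoxyaromadendrin 3-O-acetate, (2R,3R)-5,7-dihydroxy-2-(4-hydroxyphenyl)-6-methoxy-4-oxochroman-3-yl acetate
Conditions: ZnBr2 (3 equiv), n-PrSH (6 equiv), CH2Cl2, 0 °C to rt, 15 min
Reagents that add atoms: none
Why: Lewis-acid/thiol cleavage of aryl MOM acetals is over in minutes, the thiol captures the formaldehyde unit so the electron-rich ring A is not alkylated, and the non-protic, non-basic medium leaves the secondary acetate, the 6-OMe group and both stereocentres untouched.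

**Compound list**
1 | 1,3-bis(methoxymethoxy)benzene | COCOc1cccc(OCOC)c1 | starting material
2 | 2-lithio-1,3-bis(methoxymethoxy)benzene | [Li]c1c(OCOC)cccc1OCOC | intermediate
3 | dimethyl [2,6-bis(methoxymethoxy)phenyl]boronate | COB(OC)c1c(OCOC)cccc1OCOC | intermediate
4 | 2,6-bis(methoxymethoxy)phenol | Oc1c(OCOC)cccc1OCOC | intermediate
5 | 2-methoxy-1,3-bis(methoxymethoxy)benzene | COc1c(OCOC)cccc1OCOC | intermediate
6 | 2-[4-methoxy-3,5-bis(methoxymethoxy)phenyl]-4,4,5,5-tetramethyl-1,3,2-dioxaborolane | COc1c(OCOC)cc(B2OC(C)(C)C(C)(C)O2)cc1OCOC | intermediate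
7 | 4-methoxy-3,5-bis(methoxymethoxy)phenol | COc1c(OCOC)cc(O)cc1OCOC | intermediate
8 | acetoxyacetyl chloride | CC(=O)OCC(=O)Cl | starting material
9 | bromomagnesium 4-methoxy-3,5-bis(methoxymethoxy)phenolate | COc1c(OCOC)cc(O[Mg]Br)cc1OCOC | intermediate
10 | 2-[6-hydroxy-3-methoxy-2,4-bis(methoxymethoxy)phenyl]-2-oxoethyl acetate | CC(=O)OCC(=O)c1c(O)cc(OCOC)c(OC)c1OCOC | intermediate
11 | 2-hydroxy-1-[6-hydroxy-3-methoxy-2,4-bis(methoxymethoxy)phenyl]ethan-1-one | OCC(=O)c1c(O)cc(OCOC)c(OC)c1OCOC | intermediate
12 | 1-bromo-4-(methoxymethoxy)benzene | COCOc1ccc(Br)cc1 | starting material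
13 | 4-(methoxymethoxy)phenyllithium | [Li]c1ccc(OCOC)cc1 | intermediate
14 | 4-(methoxymethoxy)benzaldehyde | COCOc1ccc(C=O)cc1 | intermediate
15 | 1-(dimethoxymethyl)-4-(methoxymethoxy)benzene | COCOc1ccc(C(OC)OC)cc1 | intermediate
16 | 7-methoxy-6,8-bis(methoxymethoxy)-2-[4-(methoxymethoxy)phenyl]-1,3-benzodioxepin-5(4H)-one, racemic | O=C1COC(c2ccc(OCOC)cc2)Oc2cc(OCOC)c(OC)c(OCOC)c12 | intermediate
17 | (2R,3R)-3-hydroxy-6-methoxy-5,7-bis(methoxymethoxy)-2-[4-(methoxymethoxy)phenyl]chroman-4-one | COc1c(OCOC)cc2c(c1OCOC)C(=O)[C@H](O)[C@@H](c1ccc(OCOC)cc1)O2 | intermediate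
18 | (2R,3R)-6-methoxy-5,7-bis(methoxymethoxy)-2-[4-(methoxymethoxy)phenyl]-4-oxochroman-3-yl acetate | COc1c(OCOC)cc2c(c1OCOC)C(=O)[C@H](OC(C)=O)[C@@H](c1ccc(OCOC)cc1)O2 | intermediate
19 | 6-methoxyaromadendrin 3-O-acetate | COc1c(O)cc2c(c1O)C(=O)[C@H](OC(C)=O)[C@@H](c1ccc(O)cc1)O2 | target

**Step count**
- Total step count: 7.
- Longest linear sequence: 6 (steps 1, 2, 3, 5, 6, 7).

**Steps most likely to fail**

Step 3 may stop at O-acylation or give low conversion. The fallback sets out from 7 and comes back at 10. Oxygen is acylated on purpose (8, Et3N, CH2Cl2, 0 °C) to give the aryl ester 4-methoxy-3,5-bis(methoxymethoxy)phenyl acetoxyacetate F1. The acyl group is then moved to carbon by a photo-Fries rearrangement (254 nm, MeCN), a neutral radical-pair process. Only 10 can form, because para is blocked and both ortho positions are the same. Methanolysis as in the main route then gives 11.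

Step 5 may give a poor equilibrium position for the seven-membered acetal, or early racemic contraction under heating with acid. The fallback sets out from 11 and comes back at 16. The equilibrium method is replaced by an irreversible silyl-transfer acetalisation. TMSCl/imidazole converts 11 into the bis-silyl ether 1-[3-methoxy-2,4-bis(methoxymethoxy)-6-(trimethylsilyloxy)phenyl]-2-(trimethylsilyloxy)ethan-1-one F2. This reacts with 14 under TMSOTf (5 mol%) in CH2Cl2 at −78 °C to give 16, driven by siloxane formation at a temperature where no C–C bond formation can occur.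

Step 6 is the proposed ring contraction. The enol and the cation must coexist, and both the level and the sense of induction are unknown. The fallback uses known chalcone-epoxide chemistry, sets out from 7 (with 14) and comes back at 17.
- Phenolate 9, made from 7, is C-acetylated with acetyl chloride to 1-[6-hydroxy-3-methoxy-2,4-bis(methoxymethoxy)phenyl]ethan-1-one F3.
- Allyl bromide/K2CO3 gives 1-[6-(allyloxy)-3-methoxy-2,4-bis(methoxymethoxy)phenyl]ethan-1-one F4.
- Claisen–Schmidt condensation with 14 (KOH, EtOH) gives (E)-1-[6-(allyloxy)-3-methoxy-2,4-bis(methoxymethoxy)phenyl]-3-[4-(methoxymethoxy)phenyl]prop-2-en-1-one F5.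
- Juliá–Colonna epoxidation (poly-L-leucine, urea–H2O2, DBU, THF) gives the (2R,3S)-epoxy ketone of this chalcone F6.
- Pd(PPh3)4/morpholine frees the phenol to give the (2R,3S)-epoxy ketone with free 6-hydroxyl F7.
- Catalytic camphorsulfonic acid in CH2Cl2 closes ring C by 6-endo opening at the benzylic carbon with inversion. This gives 17, which is acetylated as in step 6.

**Further compounds**
F1 | step 3 | 4-methoxy-3,5-bis(methoxymethoxy)phenyl acetoxyacetate | CC(=O)OCC(=O)Oc1cc(OCOC)c(OC)c(OCOC)c1
F2 | step 5 | 1-[3-methoxy-2,4-bis(methoxymethoxy)-6-(trimethylsilyloxy)phenyl]-2-(trimethylsilyloxy)ethan-1-one | C[Si](C)(C)OCC(=O)c1c(O[Si](C)(C)C)cc(OCOC)c(OC)c1OCOC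
F3 | step 6 | 1-[6-hydroxy-3-methoxy-2,4-bis(methoxymethoxy)phenyl]ethan-1-one | CC(=O)c1c(O)cc(OCOC)c(OC)c1OCOC
F4 | step 6 | 1-[6-(allyloxy)-3-methoxy-2,4-bis(methoxymethoxy)phenyl]ethan-1-one | CC(=O)c1c(OCC=C)cc(OCOC)c(OC)c1OCOC
F5 | step 6 | (E)-1-[6-(allyloxy)-3-methoxy-2,4-bis(methoxymethoxy)phenyl]-3-[4-(methoxymethoxy)phenyl]prop-2-en-1-one | O=C(/C=C/c1ccc(OCOC)cc1)c1c(OCC=C)cc(OCOC)c(OC)c1OCOC
F6 | step 6 | [6-(allyloxy)-3-methoxy-2,4-bis(methoxymethoxy)phenyl]{(2R,3S)-3-[4-(methoxymethoxy)phenyl]oxiran-2-yl}methanone | O=C([C@@H]1O[C@H]1c1ccc(OCOC)cc1)c1c(OCC=C)cc(OCOC)c(OC)c1OCOC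
F7 | step 6 | [6-hydroxy-3-methoxy-2,4-bis(methoxymethoxy)phenyl]{(2R,3S)-3-[4-(methoxymethoxy)phenyl]oxiran-2-yl}methanone | O=C([C@@H]1O[C@H]1c1ccc(OCOC)cc1)c1c(O)cc(OCOC)c(OC)c1OCOC
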